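Locants: chromene O1, C2, C3, C4, C4a, C5–C8, C8a; side ring C1' (quaternary), C2' (CHMe), C3'=C4', C5', C6'. Retrosynthesis: the quinone goes back (oxidation level; C3=C4 from a C4 silyloxy helper) to a chroman-5,8-diol. Cutting C8–C8a and re-joining C5 to C8 gives a 4-(dihydropyran-5-yl)-4-hydroxycyclobutenone, and cutting C4a–C5 leaves a 5-bromo-3,4-dihydro-2H-pyran and 3-methoxycyclobutene-1,2-dione.
Enabling feature: in the quinone ring the arc C5(=O)–C6(OMe)=C7H–C8(=O) is a ring-expanded 3-methoxycyclobutene-1,2-dione. The remaining edge C4a=C8a is also the enol-ether double bond O1–C8a=C4a of the pyran ring, so the finished pyran can act as the alkenyl arm of a cyclobutenone-to-quinone ring expansion.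
The bromodihydropyran is cut at O1–C8a (alkynol cycloisomerisation) and C4–C4a (acetylide addition). The C2–O1 bond comes from epoxidation and hydride opening of a (Z)-allylic alcohol. That alcohol is cut at C3'=C4' (ring-closing metathesis), at the bond from C2 to the CH2CH2 linker (B-alkyl Suzuki–Miyaura coupling) and at C1'–C2' (Ireland–Claisen rearrangement of geranyl propionate).
Forward order: chain assembly, cyclohexene ring (step 6), dihydropyran ring (step 12), temporary four-membered ring attached (step 15), quinone carbocycle closed last (step 16), then C3=C4 and the quinone level released (step 17).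
Stereochemistry: C1' and C2' arise together in one chair Claisen transition state (relative: alkene and enolate geometry; absolute: chiral boron ligand). C2 comes from reagent-controlled Sharpless epoxidation. C4 and the cyclobutenol carbon are helper centres that vanish.
Key step: step 16

Assumption: the (R,R)-configured boron controller is taken to give the (2R,3S)-acid of step 1; this sense of induction is assigned by analogy only, and the mirror-image controller would be used otherwise with nothing else changed.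
Remark: the silyloxy carbon C4 and the cyclobutenol carbon are carried as epimer mixtures (left undefined in the SMILES) because both become planar before the target.

Step 1
Reactants: 1 geranyl propionate [(2E)-3,7-dimethylocta-2,6-dien-1-yl propanoate]
Product: 3 (2R,3S)-3-ethenyl-2,3,7-trimethyloct-6-enoic acid, via boron ketene acetal 2 (not isolated)
Conditions: (R,R)-[ArSO2NHCH(Ph)]2 (Ar = 3,5-(CF3)2C6H3), BBr3, CH2Cl2, rt, then vacuum; 1, i-Pr2NEt, CH2Cl2, −78 °C, then −20 °C; aq. work-up
Reagents that add atoms: none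
Why: Enantioselective Ireland–Claisen rearrangement in which soft enolisation with the C2-symmetric bromoborane and i-Pr2NEt in CH2Cl2 gives enolate 2 with methyl cis to O–B, and its chair transition state on the (E)-trisubstituted geranyl alkene forms C1'–C2' so that both stereocentres arise in one event (the two methyl groups trans on the future ring, vinyl cis to the C2' methyl), the absolute sense coming from the boron ligand.

Step 2
Reactants: 4 but-2-yn-1-ol
Product: 5 (Z)-3-iodobut-2-en-1-ol
Conditions: NaAlH2(OCH2CH2OMe)2 (Red-Al), THF, 0 °C → rt; N-iodosuccinimide, −78 °C → 0 °C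
Reagents that add atoms: N-iodosuccinimide, O=C1CCC(=O)N1I
Why: Alkoxide-directed trans-hydroalumination of the propargylic alcohol places aluminium on C3 cis to the CH2O group, and iodinolysis with retention gives the (Z)-iodide.

Step 3
Reactants: 3 (2R,3S)-3-ethenyl-2,3,7-trimethyloct-6-enoic acid; 5 (Z)-3-iodobut-2-en-1-ol
Product: 7 (2R,3S,6Z)-8-hydroxy-2,3,6-trimethyl-3-(4-methylpent-3-en-1-yl)oct-6-enoic acid, via alkylborane 6 (not isolated)
Conditions: 9-BBN-H (2.3 equiv), THF, 0 °C → rt; then 5, PdCl2(dppf) (5 mol %), AsPh3, aq. NaOH, THF–DMF, rt; H3O+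
Reagents that add atoms: none
Why: 9-BBN-H adds only to the monosubstituted vinyl group (the carboxyl group is merely tied up as its slowly reduced boron ester and the trisubstituted alkene is too hindered), and the B-alkyl Suzuki–Miyaura coupling joins the primary borane 6 to 5 with retention of the (Z)-geometry and without touching a stereocentre.

Step 4
Reactants: 7 (2R,3S,6Z)-8-hydroxy-2,3,6-trimethyl-3-(4-methylpent-3-en-1-yl)oct-6-enoic acid
Product: 8 (3R,4S,7Z)-9-hydroxy-3,4,7-trimethyl-4-(4-methylpent-3-en-1-yl)non-7-en-2-one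
Conditions: MeLi (5 equiv), Et2O, 0 °C → rt; inverse quench into cold 1 M HCl
Reagents that add atoms: methyllithium, [Li]C
Why: Addition of methyllithium to the lithium carboxylate stops at the gem-dialkoxide, which releases the methyl ketone only on quench (acid-to-methyl-ketone conversion), so over-addition and enolisation at the future C2' are avoided.

Step 5
Reactants: 8 (3R,4S,7Z)-9-hydroxy-3,4,7-trimethyl-4-(4-methylpent-3-en-1-yl)non-7-en-2-one
Product: 9 (2Z,6S,7S)-3,6,7,8-tetramethyl-6-(4-methylpent-3-en-1-yl)nona-2,8-dien-1-ol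
Conditions: Ph3PCH3Br, KOt-Bu (3.5 equiv each), THF, 0 °C → 40 °C
Reagents that add atoms: methyltriphenylphosphonium bromide (as its ylide), C[P+](c1ccccc1)(c1ccccc1)c1ccccc1.[Br-]
Why: Wittig methylenation, in which any enolisation by the ylide should occur at the unhindered methyl side and so leave the adjacent stereocentre intact (its descriptor changes from R to S only because the priorities change).

Step 6
Reactants: 9 (2Z,6S,7S)-3,6,7,8-tetramethyl-6-(4-methylpent-3-en-1-yl)nona-2,8-dien-1-ol
Product: 10 (2Z)-3-methyl-5-[(1S,2R)-1,2,3-trimethylcyclohex-3-en-1-yl]pent-2-en-1-ol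
Conditions: second-generation Hoveyda–Grubbs catalyst (5 mol %), 1,4-benzoquinone (10 mol %), toluene, 80 °C, Ar sparge
Reagents that add atoms: none
Why: Ring-closing metathesis of the 1,1-disubstituted alkene and the isopropylidene alkene gives the six-membered ring with the trisubstituted C3'=C4' bond and volatile isobutene, whereas closures onto the allylic-alcohol alkene would need a tetrasubstituted or a seven-membered ring alkene.

Step 7
Reactants: 10 (2Z)-3-methyl-5-[(1S,2R)-1,2,3-trimethylcyclohex-3-en-1-yl]pent-2-en-1-ol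
Product: 11 [(2R,3S)-3-methyl-3-{2-[(1S,2R)-1,2,3-trimethylcyclohex-3-en-1-yl]ethyl}oxiran-2-yl]methanol
Conditions: Ti(Oi-Pr)4 (10 mol %), D-(−)-diethyl tartrate (12 mol %), t-BuOOH, 4 Å MS, CH2Cl2, −20 °C
Reagents that add atoms: tert-butyl hydroperoxide, CC(C)(C)OO
Why: Sharpless asymmetric epoxidation, in which the allylic hydroxyl group selects this alkene over the ring alkene and D-(−)-tartrate delivers oxygen to the face that makes the methyl-bearing carbon (future C2) S, as for nerol-type (Z)-allylic alcohols, under reagent control independent of the remote ring stereocentres.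

Step 8
Reactants: 11 [(2R,3S)-3-methyl-3-{2-[(1S,2R)-1,2,3-trimethylcyclohex-3-en-1-yl]ethyl}oxiran-2-yl]methanol
Product: 12 (3S)-3-methyl-5-[(1S,2R)-1,2,3-trimethylcyclohex-3-en-1-yl]pentane-1,3-diol
Conditions: NaAlH2(OCH2CH2OMe)2 (Red-Al), THF, 0 °C → rt
Reagents that add atoms: none
Why: Hydroxyl-directed reductive epoxide opening, in which the alkoxyaluminate delivers hydride to the secondary epoxide carbon next to the carbinol, so the C–O bond at the tertiary stereocentre is kept and the 1,3-diol results.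

Step 9
Reactants: 12 (3S)-3-methyl-5-[(1S,2R)-1,2,3-trimethylcyclohex-3-en-1-yl]pentane-1,3-diol
Product: 13 (3S)-3-hydroxy-3-methyl-5-[(1S,2R)-1,2,3-trimethylcyclohex-3-en-1-yl]pentanal
Conditions: TEMPO (10 mol %), PhI(OAc)2, CH2Cl2, rt
Reagents that add atoms: none
Why: Oxoammonium (TEMPO) oxidation converts only the primary alcohol because the tertiary one cannot be oxidised, and the nearly neutral medium spares the β-hydroxy aldehyde from dehydration.

Step 10
Reactants: 13 (3S)-3-hydroxy-3-methyl-5-[(1S,2R)-1,2,3-trimethylcyclohex-3-en-1-yl]pentanal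
Product: 14 (5S)-5-methyl-7-[(1S,2R)-1,2,3-trimethylcyclohex-3-en-1-yl]hept-1-yne-3,5-diol (both C3 epimers)
Conditions: HC≡CMgBr (3 equiv), THF, −78 °C → 0 °C
Reagents that add atoms: ethynylmagnesium bromide, C#C[Mg]Br
Why: Grignard 1,2-addition of the acetylide (one equivalent is spent on the tertiary hydroxyl group) brings in C4a and C8a, and the new carbinol centre (future C4) is left uncontrolled because it is erased in step 17.

Step 11
Reactants: 14 (5S)-5-methyl-7-[(1S,2R)-1,2,3-trimethylcyclohex-3-en-1-yl]hept-1-yne-3,5-diol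
Product: 15 (5S)-3-[(tert-butyldimethylsilyl)oxy]-5-methyl-7-[(1S,2R)-1,2,3-trimethylcyclohex-3-en-1-yl]hept-1-yn-5-ol
Conditions: TBSCl, imidazole, DMF, rt
Reagents that add atoms: tert-butyldimethylsilyl chloride, CC(C)(C)[Si](C)(C)Cl
Why: Silylation with TBSCl and imidazole discriminates the secondary propargylic alcohol from the hindered tertiary one, which must stay free as the future ring oxygen.

Step 12
Reactants: 15 (5S)-3-[(tert-butyldimethylsilyl)oxy]-5-methyl-7-[(1S,2R)-1,2,3-trimethylcyclohex-3-en-1-yl]hept-1-yn-5-ol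
Product: 16 (2S)-4-[(tert-butyldimethylsilyl)oxy]-2-methyl-2-{2-[(1S,2R)-1,2,3-trimethylcyclohex-3-en-1-yl]ethyl}-3,4-dihydro-2H-pyran
Conditions: W(CO)6 (25 mol %), DABCO, THF, hν (350 nm), 60 °C
Reagents that add atoms: none
Why: Endo-selective alkynol cycloisomerisation, in which photogenerated W(CO)5 activates the terminal alkyne in its vinylidene form and the tertiary hydroxyl group, helped by the geminal disubstitution, attacks the terminal carbon (6-endo) to give the enol ether O1–C8a=C4a without touching C2.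

Step 13
Reactants: 16 (2S)-4-[(tert-butyldimethylsilyl)oxy]-2-methyl-2-{2-[(1S,2R)-1,2,3-trimethylcyclohex-3-en-1-yl]ethyl}-3,4-dihydro-2H-pyran
Product: 18 (2S)-5-bromo-4-[(tert-butyldimethylsilyl)oxy]-2-methyl-2-{2-[(1S,2R)-1,2,3-trimethylcyclohex-3-en-1-yl]ethyl}-3,4-dihydro-2H-pyran, via dibromide 17 (not isolated)
Conditions: Br2 (1.0 equiv, slow addition), CH2Cl2, −78 °C; DBU, −78 °C → rt
Reagents that add atoms: bromine, BrBr
Why: Bromination–dehydrobromination of an enol ether, which is far more nucleophilic than the hindered trisubstituted ring alkene, after which DBU removes the C4a hydrogen and the anomeric bromide of 17 to leave the vinyl bromide.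

Step 14
Reactants: 19 dimethyl squarate (3,4-dimethoxycyclobut-3-ene-1,2-dione)
Product: 21 3-methoxycyclobut-3-ene-1,2-dione (methyl semisquarate), via hydroxycyclobutenone 20 (not isolated)
Conditions: LiAlH(Ot-Bu)3 (1.05 equiv), THF, −78 °C → −20 °C; 6 M HCl, CH2Cl2, rt
Reagents that add atoms: water, O
Why: The bulky hydride adds 1,2 to one squarate carbonyl group, then acid ionises the carbinol of 20, water adds to the alkoxy-stabilised cation and methanol leaves, which is the standard squarate-to-semisquarate conversion.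

Step 15
Reactants: 18 (2S)-5-bromo-4-[(tert-butyldimethylsilyl)oxy]-2-methyl-2-{2-[(1S,2R)-1,2,3-trimethylcyclohex-3-en-1-yl]ethyl}-3,4-dihydro-2H-pyran; 21 3-methoxycyclobut-3-ene-1,2-dione
Product: 23 4-hydroxy-3-methoxy-4-[(2S)-4-[(tert-butyldimethylsilyl)oxy]-2-methyl-2-{2-[(1S,2R)-1,2,3-trimethylcyclohex-3-en-1-yl]ethyl}-3,4-dihydro-2H-pyran-5-yl]cyclobut-2-en-1-one, via vinyllithium 22 (not isolated)
Conditions: t-BuLi (2.0 equiv), Et2O, −78 °C; 21 in THF, −78 °C; sat. aq. NH4Cl, −78 °C → rt
Reagents that add atoms: none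
Why: Bromine–lithium exchange at −78 °C outruns ring-opening β-elimination of 22, and the vinyllithium adds 1,2 to the ketone-like carbonyl next to C–OMe rather than to the vinylogous-ester carbonyl, which fixes the later place of the methoxy group, the new carbinol centre being irrelevant.

Step 16
Reactants: 23 4-hydroxy-3-methoxy-4-[(2S)-4-[(tert-butyldimethylsilyl)oxy]-2-methyl-2-{2-[(1S,2R)-1,2,3-trimethylcyclohex-3-en-1-yl]ethyl}-3,4-dihydro-2H-pyran-5-yl]cyclobut-2-en-1-one
Product: 26 (2S)-4-[(tert-butyldimethylsilyl)oxy]-6-methoxy-2-methyl-2-{2-[(1S,2R)-1,2,3-trimethylcyclohex-3-en-1-yl]ethyl}-3,4-dihydro-2H-chromene-5,8-diol, via dienylketene 24 (not isolated), via cyclohexadienone 25 (not isolated)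
Conditions: toluene (degassed, dilute), 110 °C, Ar, dark
Reagents that add atoms: none
Why: Heating opens the strained cyclobutenone 23 by conrotatory four-electron cleavage of the C5–C8 bond, and the donor hydroxyl group rotates outward (torquoselectivity), so the dihydropyranyl arm turns inward next to the ketene of 24. The dienylketene then closes the six-membered carbocycle by thermal disrotatory six-electron electrocyclisation, forming the C8–C8a bond, and dienone 25 enolises irreversibly to the aromatic hydroquinone 26. The closest known reaction type is the Moore rearrangement of 4-alkenyl-4-hydroxycyclobutenones to hydroquinones. No lasting stereocentre is formed, since C8a is sp3 only in 25, the carbinol carbon of 23 becomes the planar C5, and C2, C1' and C2' lie outside the reacting array. The regiochemistry (methoxy on C6 next to C5, hydrogen on C7) needs no selection here because it is written into 23 by the site of addition in step 15, and the one selectivity required, inward rotation of the alkenyl arm, is secured by the free hydroxyl group. Release of four-ring strain and aromatisation drive the change, while the ring alkene and the silyl ether are spectators at this temperature.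

Step 17
Reactants: 26 (2S)-4-[(tert-butyldimethylsilyl)oxy]-6-methoxy-2-methyl-2-{2-[(1S,2R)-1,2,3-trimethylcyclohex-3-en-1-yl]ethyl}-3,4-dihydro-2H-chromene-5,8-diol
Product: 28 (2S)-6-methoxy-2-methyl-2-{2-[(1S,2R)-1,2,3-trimethylcyclohex-3-en-1-yl]ethyl}-2H-chromene-5,8-dione (target), via chromenediol 27 (not isolated)
Conditions: camphorsulfonic acid (10 mol %), toluene, rt, Ar, dark; then Ag2O, rt
Reagents that add atoms: none
Why: Mild acid ionises the C4–O bond, the cation being stabilised by the ortho hydroxyl group on C5 and by O1 through C8a, loss of a C3 hydrogen gives the 2H-chromene (the E1 dehydration type used for chroman-4-ols), and Ag2O oxidises hydroquinone 27 to the quinone without touching either alkene or C2.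

Compound list
1 | geranyl propionate | CCC(=O)OC/C=C(C)/CCC=C(C)C | starting material
2 | boron ketene acetal of 1 (methyl cis to O–B; (4R,5R)-diazaborolidine) | C/C=C(\OB1N(S(=O)(=O)c2cc(cc(c2)C(F)(F)F)C(F)(F)F)[C@H](c2ccccc2)[C@@H](c2ccccc2)N1S(=O)(=O)c1cc(cc(c1)C(F)(F)F)C(F)(F)F)OC/C=C(C)/CCC=C(C)C | intermediate
3 | (2R,3S)-3-ethenyl-2,3,7-trimethyloct-6-enoic acid | OC(=O)[C@H](C)[C@](C)(C=C)CCC=C(C)C | intermediate
4 | but-2-yn-1-ol | CC#CCO | starting material
5 | (Z)-3-iodobut-2-en-1-ol | C/C(I)=C/CO | intermediate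
6 | B-alkyl-9-BBN adduct of 3 (carboxyl group as 9-BBN ester) | O=C(OB1C2CCCC1CCC2)[C@H](C)[C@](C)(CCB1C2CCCC1CCC2)CCC=C(C)C | intermediate
7 | (2R,3S,6Z)-8-hydroxy-2,3,6-trimethyl-3-(4-methylpent-3-en-1-yl)oct-6-enoic acid | OC(=O)[C@H](C)[C@](C)(CC/C(C)=C\CO)CCC=C(C)C | intermediate
8 | (3R,4S,7Z)-9-hydroxy-3,4,7-trimethyl-4-(4-methylpent-3-en-1-yl)non-7-en-2-one | CC(=O)[C@H](C)[C@](C)(CC/C(C)=C\CO)CCC=C(C)C | intermediate
9 | (2Z,6S,7S)-3,6,7,8-tetramethyl-6-(4-methylpent-3-en-1-yl)nona-2,8-dien-1-ol | C=C(C)[C@H](C)[C@](C)(CC/C(C)=C\CO)CCC=C(C)C | intermediate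
10 | (2Z)-3-methyl-5-[(1S,2R)-1,2,3-trimethylcyclohex-3-en-1-yl]pent-2-en-1-ol | OC/C=C(C)\CC[C@]1(C)CCC=C(C)[C@@H]1C | intermediate
11 | [(2R,3S)-3-methyl-3-{2-[(1S,2R)-1,2,3-trimethylcyclohex-3-en-1-yl]ethyl}oxiran-2-yl]methanol | OC[C@H]1O[C@@]1(C)CC[C@]2(C)CCC=C(C)[C@@H]2C | intermediate
12 | (3S)-3-methyl-5-[(1S,2R)-1,2,3-trimethylcyclohex-3-en-1-yl]pentane-1,3-diol | OCC[C@@](C)(O)CC[C@]1(C)CCC=C(C)[C@@H]1C | intermediate
13 | (3S)-3-hydroxy-3-methyl-5-[(1S,2R)-1,2,3-trimethylcyclohex-3-en-1-yl]pentanal | O=CC[C@@](C)(O)CC[C@]1(C)CCC=C(C)[C@@H]1C | intermediate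
14 | (5S)-5-methyl-7-[(1S,2R)-1,2,3-trimethylcyclohex-3-en-1-yl]hept-1-yne-3,5-diol, C3 epimers | C#CC(O)C[C@@](C)(O)CC[C@]1(C)CCC=C(C)[C@@H]1C | intermediate
15 | (5S)-3-[(tert-butyldimethylsilyl)oxy]-5-methyl-7-[(1S,2R)-1,2,3-trimethylcyclohex-3-en-1-yl]hept-1-yn-5-ol, C3 epimers | C#CC(O[Si](C)(C)C(C)(C)C)C[C@@](C)(O)CC[C@]1(C)CCC=C(C)[C@@H]1C | intermediate
16 | (2S)-4-silyloxy-2-methyl-2-{2-[(1S,2R)-1,2,3-trimethylcyclohex-3-en-1-yl]ethyl}-3,4-dihydro-2H-pyran, C4 epimers | C[C@]1(CC[C@]2(C)CCC=C(C)[C@@H]2C)CC(O[Si](C)(C)C(C)(C)C)C=CO1 | intermediate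
17 | (2S)-5,6-dibromo-4-silyloxy-2-methyl-2-{2-[(1S,2R)-1,2,3-trimethylcyclohex-3-en-1-yl]ethyl}tetrahydropyran | C[C@]1(CC[C@]2(C)CCC=C(C)[C@@H]2C)CC(O[Si](C)(C)C(C)(C)C)C(Br)C(Br)O1 | intermediate
18 | (2S)-5-bromo-4-silyloxy-2-methyl-2-{2-[(1S,2R)-1,2,3-trimethylcyclohex-3-en-1-yl]ethyl}-3,4-dihydro-2H-pyran | C[C@]1(CC[C@]2(C)CCC=C(C)[C@@H]2C)CC(O[Si](C)(C)C(C)(C)C)C(Br)=CO1 | intermediate
19 | dimethyl squarate | COC1=C(OC)C(=O)C1=O | starting material
20 | 4-hydroxy-2,3-dimethoxycyclobut-2-en-1-one | COC1=C(OC)C(O)C1=O | intermediate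
21 | 3-methoxycyclobut-3-ene-1,2-dione | COC1=CC(=O)C1=O | intermediate
22 | 5-lithio derivative of 18 (lithium in place of bromine) | C[C@]1(CC[C@]2(C)CCC=C(C)[C@@H]2C)CC(O[Si](C)(C)C(C)(C)C)C([Li])=CO1 | intermediate
23 | 4-hydroxy-3-methoxy-4-(dihydropyran-5-yl)cyclobut-2-en-1-one (full name in step 15) | COC1=CC(=O)C1(O)C2=CO[C@@](C)(CC[C@]3(C)CCC=C(C)[C@@H]3C)CC2O[Si](C)(C)C(C)(C)C | intermediate
24 | dienylketene from ring opening of 23 (hydroxyl outward, pyranyl cis to the ketene arm) | O=C=C/C(OC)=C(/O)C1=CO[C@@](C)(CC[C@]2(C)CCC=C(C)[C@@H]2C)CC1O[Si](C)(C)C(C)(C)C | intermediate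
25 | (2S)-4-silyloxy-5-hydroxy-6-methoxy-2-methyl-2-{…ethyl}-2,3,4,8a-tetrahydro-8H-chromen-8-one | COC1=CC(=O)C2O[C@@](C)(CC[C@]3(C)CCC=C(C)[C@@H]3C)CC(O[Si](C)(C)C(C)(C)C)C2=C1O | intermediate
26 | (2S)-4-silyloxy-6-methoxy-2-methyl-2-{2-[(1S,2R)-1,2,3-trimethylcyclohex-3-en-1-yl]ethyl}chromane-5,8-diol | COc1cc(O)c2O[C@@](C)(CC[C@]3(C)CCC=C(C)[C@@H]3C)CC(O[Si](C)(C)C(C)(C)C)c2c1O | intermediate
27 | (2S)-6-methoxy-2-methyl-2-{2-[(1S,2R)-1,2,3-trimethylcyclohex-3-en-1-yl]ethyl}-2H-chromene-5,8-diol | COc1cc(O)c2O[C@@](C)(CC[C@]3(C)CCC=C(C)[C@@H]3C)C=Cc2c1O | intermediate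
28 | (2S)-6-methoxy-2-methyl-2-{2-[(1S,2R)-1,2,3-trimethylcyclohex-3-en-1-yl]ethyl}-2H-chromene-5,8-dione | COC1=CC(=O)C2=C(C=C[C@](C)(CC[C@]3(C)CCC=C(C)[C@@H]3C)O2)C1=O | target

Total step count: 17. Longest linear sequence: 15 steps (1, 3–13, 15–17).

Steps most likely to fail

Step 15.
- What may go wrong: ring-opening β-elimination of the lithiated enol ether before it is trapped, proton transfer from the ring C–H of 21, or conjugate addition in place of carbonyl addition.
- Approach of the fallback: no organolithium and no squarate. The carbocycle is still the last ring closed, now by a Danheiser benzannulation. It sets out from 18 and comes back to the route at 28.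
- Stille coupling of 18 with tributyl(1-ethoxyvinyl)stannane under Pd(PPh3)4 gives the 5-(1-ethoxyvinyl)dihydropyran F1. Its exocyclic enol ether is hydrolysed on wet silica to the 5-acetyl compound F2.
- LiN(SiMe3)2 and CF3CO2CH2CF3 give the trifluoroacetylated ketone F3. Mesyl azide with Et3N turns F3 into the diazoketone F4 by detrifluoroacetylative diazo transfer.
- Irradiation (300 nm) with methoxyacetylene starts a photo-Wolff rearrangement. This is followed by [2+2] addition, four-electron opening and six-electron closure to the 6-methoxychroman-8-ol F5.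
- Camphorsulfonic acid removes silanol to give the chromen-8-ol F6. The Teuber oxidation with (KSO3)2NO then places the C5 oxygen para to the phenol and gives 28.

Step 1.
- What may go wrong: slow rearrangement of the hindered trisubstituted allyl terminus at the low temperature the boron enolate tolerates, erosion of enolate geometry, or the wrong or an insufficient sense of face selection.
- Approach of the fallback: relative control by the ordinary silyl ketene acetal, absolute control by separation on a purchased auxiliary. It sets out from 1 and comes back at 3.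
- Enolisation of 1 with LiN(i-Pr)2 in THF–DMPU and silylation with TBSCl give the (Z)-silyl ketene acetal F7, which has the same geometry as 2.
- Warming brings about the Ireland–Claisen rearrangement to the racemic silyl ester F8. Its hydrolysis gives 3 together with its mirror image F9.
- Coupling (PivCl, Et3N, LiCl) with (S)-4-benzyloxazolidin-2-one gives the imide of 3, F10, and the imide of the mirror-image acid, F11. The two are separated by chromatography.
- LiOOH cleaves F10 to 3.

Step 12.
- What may go wrong: sluggish capture by the hindered tertiary hydroxyl group, exo instead of endo closure, or loss of the propargylic oxygen at the metal.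
- Approach of the fallback: polar 6-endo oxa-Michael closure of an ynone in place of vinylidene catalysis, which also replaces steps 11 and 13. It sets out from 14 and comes back at 22.
- MnO2 oxidises the propargylic alcohol of 14 to the ynone F12. Catalytic AgOTf closes F12 to the 2,3-dihydro-4H-pyran-4-one F13.
- I2 and pyridine iodinate the α-carbon (C4a) to the iodopyranone F14, a reaction that simple alkenes do not undergo.
- Luche reduction (NaBH4, CeCl3) gives the allylic alcohol F15, and TBSCl with imidazole gives the silyl ether F16.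
- Iodine–lithium exchange (t-BuLi, −78 °C) gives 22.

Further compounds
F1 | step 15 | (2S)-5-(1-ethoxyethenyl)-4-silyloxy-2-methyl-2-{2-[(1S,2R)-1,2,3-trimethylcyclohex-3-en-1-yl]ethyl}-3,4-dihydro-2H-pyran | C=C(OCC)C1=CO[C@@](C)(CC[C@]2(C)CCC=C(C)[C@@H]2C)CC1O[Si](C)(C)C(C)(C)C
F2 | step 15 | 5-acetyl analogue of 18 | CC(=O)C1=CO[C@@](C)(CC[C@]2(C)CCC=C(C)[C@@H]2C)CC1O[Si](C)(C)C(C)(C)C
F3 | step 15 | 4,4,4-trifluoro-1-(dihydropyran-5-yl)butane-1,3-dione derived from F2 | O=C(CC(=O)C(F)(F)F)C1=CO[C@@](C)(CC[C@]2(C)CCC=C(C)[C@@H]2C)CC1O[Si](C)(C)C(C)(C)C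
F4 | step 15 | 5-(diazoacetyl) analogue of 18 | [N-]=[N+]=CC(=O)C1=CO[C@@](C)(CC[C@]2(C)CCC=C(C)[C@@H]2C)CC1O[Si](C)(C)C(C)(C)C
F5 | step 15 | (2S)-4-silyloxy-6-methoxy-2-methyl-2-{2-[(1S,2R)-1,2,3-trimethylcyclohex-3-en-1-yl]ethyl}chroman-8-ol | COc1cc(O)c2O[C@@](C)(CC[C@]3(C)CCC=C(C)[C@@H]3C)CC(O[Si](C)(C)C(C)(C)C)c2c1
F6 | step 15 | (2S)-6-methoxy-2-methyl-2-{2-[(1S,2R)-1,2,3-trimethylcyclohex-3-en-1-yl]ethyl}-2H-chromen-8-ol | COc1cc(O)c2O[C@@](C)(CC[C@]3(C)CCC=C(C)[C@@H]3C)C=Cc2c1
F7 | step 1 | (Z)-tert-butyldimethylsilyl ketene acetal of 1 (methyl cis to O–Si) | C/C=C(\O[Si](C)(C)C(C)(C)C)OC/C=C(C)/CCC=C(C)C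
F8 | step 1 | tert-butyldimethylsilyl ester of 3, racemic (one enantiomer drawn) | CC(C)(C)[Si](C)(C)OC(=O)[C@H](C)[C@](C)(C=C)CCC=C(C)C
F9 | step 1 | (2S,3R)-3-ethenyl-2,3,7-trimethyloct-6-enoic acid (mirror image of 3) | OC(=O)[C@@H](C)[C@@](C)(C=C)CCC=C(C)C
F10 | step 1 | (4S)-4-benzyl-3-[(2R,3S)-3-ethenyl-2,3,7-trimethyloct-6-enoyl]oxazolidin-2-one | O=C1OC[C@H](Cc2ccccc2)N1C(=O)[C@H](C)[C@](C)(C=C)CCC=C(C)C
F11 | step 1 | (4S)-4-benzyl-3-[(2S,3R)-3-ethenyl-2,3,7-trimethyloct-6-enoyl]oxazolidin-2-one | O=C1OC[C@H](Cc2ccccc2)N1C(=O)[C@@H](C)[C@@](C)(C=C)CCC=C(C)C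
F12 | step 12 | (5S)-5-hydroxy-5-methyl-7-[(1S,2R)-1,2,3-trimethylcyclohex-3-en-1-yl]hept-1-yn-3-one | C#CC(=O)C[C@@](C)(O)CC[C@]1(C)CCC=C(C)[C@@H]1C
F13 | step 12 | (2S)-2-methyl-2-{2-[(1S,2R)-1,2,3-trimethylcyclohex-3-en-1-yl]ethyl}-2,3-dihydro-4H-pyran-4-one | C[C@]1(CC[C@]2(C)CCC=C(C)[C@@H]2C)CC(=O)C=CO1
F14 | step 12 | 5-iodo derivative of F13 | C[C@]1(CC[C@]2(C)CCC=C(C)[C@@H]2C)CC(=O)C(I)=CO1
F15 | step 12 | (2S)-5-iodo-2-methyl-2-{2-[(1S,2R)-1,2,3-trimethylcyclohex-3-en-1-yl]ethyl}-3,4-dihydro-2H-pyran-4-ol | C[C@]1(CC[C@]2(C)CCC=C(C)[C@@H]2C)CC(O)C(I)=CO1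
F16 | step 12 | tert-butyldimethylsilyl ether of F15 (iodo analogue of 18) | C[C@]1(CC[C@]2(C)CCC=C(C)[C@@H]2C)CC(O[Si](C)(C)C(C)(C)C)C(I)=CO1
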